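Early on the flask holds no target, so each unit of starting material that reacts enters the books as target. That entry is the one worth following.

all flasks: starting material 0.25 M; partner 0.500 M; second substrate 0.250 M
- north-west: third substrate 0.125 M; time 6.0 h; plug flow through a tube for 6.0 h, no back-mixing
- north-east: third substrate 0.125 M; time 6.0 h; everything together in a closed stirred flask, run for 6.0 h
- east: third substrate 0.125 M (fed, over 4.80 h); time 6.0 h; all but third substrate at the start; third substrate goes in evenly over 4.80 h, the run ends at 6.0 h
- south-east: third substrate 0.125 M; a single well-mixed tank run continuously and read at steady state, 6.0 h in it on average

    starting material + partner → target (k1 = 1.2 × 10⁻⁴ M⁻¹ s⁻¹)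
    second substrate + partner → second product (k2 = 1.2 × 10⁻⁵ M⁻¹ s⁻¹)
    third substrate + partner → third product (k3 = 2.5 × 10⁻⁴ M⁻¹ s⁻¹)
    starting material + target → side product (k4 = 1.2 × 10⁻⁴ M⁻¹ s⁻¹)
    second substrate → decomposition product (k5 = 2.1 × 10⁻⁸ s⁻¹)
    second substrate ⇌ dormant form (K6 = 0.56, k6 = 1.1 × 10⁻⁴ s⁻¹)

- a species is counted by the starting material in it: one side product counts as two
- the stated concentrations are those of everything mixed, before any reaction; amounts are the same in each set-up
- the feed brings no volume worth counting
- run time (north-west): 6.0 h

1. the set-up with the highest amount of target at the outlet or at the end, in percent of the starting material put in ("none" if the first two lie within 2 percentage points) (north-west / north-east / east / south-east / none)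
2. amount of target at the outlet or at the end, in percent of the starting material put in, north-west
3. amount of target at the outlet or at the end, in percent of the starting material put in, north-east
4. amount of target at the outlet or at the end, in percent of the starting material put in, east
5. amount of target at the outlet or at the end, in percent of the starting material put in, south-east

A slice in the north-west tube passes through the same 6.0 h as the closed north-east flask, so the two share one set of books. These are kept in fractions of the starting-material charge, and side product holds two units per molecule.

Once target stands, steps 1 and 4 both draw on starting material, so its concentration cancels from their ratio. With target as a fraction of the starting-material charge and partner as a fraction of its own charge, the loss ratio (step 4 over step 1) is target divided by cover times partner. The cover, a selectivity factor, is the rate constant of step 1 times the partner charge over the rate constant of step 4 times the starting-material charge: 2.00. Target stops rising when the loss ratio reaches one.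

My ledger for the closed flask takes partner at 0.7 of its charge on average. The third substrate has a half-life of 1.5 h, shorter than the run, so its whole charge is booked against partner. The second substrate's half-life of 32 h is longer than the run, so it is booked at zero. Target is guessed at 0.7 of what reacted, and the mean loss ratio at 0.5 of its end value.

Reacted by step 1 alone: 59.6%

Partner at the end: 45.2%

Mean loss ratio: 0.231

Starting material left: 32.7%

Target: 42.0%

Side product: 25.2%

In east the third substrate enters over 4.80 h, longer than its half-life, so partner should stand higher there and east should beat the closed flask. The reckoning stops at this direction and gives no figure for the south-east tank.

The forecast gives 43.7% for north-west, 43.7% for north-east, 46.7% for east and 30.2% for south-east, with east best, since in east “partner stays higher early on, so target formation wins more against the side reaction”. Its closed-flask figure stands above my 42.0%.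

The simulation gives 44.3%, 44.3%, 47.4% and 30.3% in that order, with east best. At 6.00 h east keeps 52.5% of its partner, against 48.9% in north-east. The loss ratio of east then reads 0.452, below one. A neighbour flask like east but with 1.0 M of starting material has a cover of 0.500. At 6.00 h it holds target 14.7% and partner 14.6%, so its loss ratio reads 2.01, above one, with side product at 45.4%.

All constants are those of an exercise; no experiment stands behind them.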